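Assumption: carotenoid locants are used with unprimed numbers on the acetylenic β half and primed numbers on the ε half, so the target is all-E (3R,3'S,6'R)-7,8-didehydro-β,ε-carotene-3,3',6'-triol.

## Retrosynthetic overview

1. C11=C12 (last C–C bond): Wittig reaction of the ε-half C25 aldehyde 25 with the acetylenic C15 tributylphosphonium salt 33, then desilylation.
2. C13=C14 (key bond): crossed aldol condensation of the C22 pentaenal 22 with propanal 23 gives 25.
3. C11'=C12': Wittig reaction of the ε C15 aldehyde 11 with the C7 acetal phosphonium salt 19 (from fumaraldehyde bis-acetal), then acetal hydrolysis.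
4. 11 comes from acetylide addition of the (E)-enynol 4 to the (R)-silyloxy enone 3, alkyne-to-E-alkene reduction, oxidation and Mitsunobu inversion at C3'; 33 comes from Sonogashira coupling of enol triflate 30 with the same enynol.
5. No ring is formed: both six-membered rings are carried from 4-oxoisophorone 1 through two enantiomeric transfer hydrogenations (ε ring first in the step order, β ring second).

## Route

**Step 1**
Reactants: 1 4-oxoisophorone
Product: 2 (4R)-4-hydroxy-2,6,6-trimethylcyclohex-2-en-1-one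
Conditions: RuCl[(R,R)-TsDPEN](p-cymene) (0.5 mol%), KOtBu (1 mol%), iPrOH, 25 °C; recrystallise
Reagents that add atoms: none
Why: Noyori asymmetric transfer hydrogenation reduces only the less hindered C4 carbonyl, and the (R,R)-ligand is expected to set the 4R carbinol by the usual model in which the enone π-system takes the place of the aryl group (ee raised by crystallisation).

**Step 2**
Reactants: 2 (4R)-hydroxy enone
Product: 3 (4R)-4-[(tert-butyldimethylsilyl)oxy]-2,6,6-trimethylcyclohex-2-en-1-one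
Conditions: TBSCl, imidazole, DMF, rt
Reagents that add atoms: tert-butyldimethylsilyl chloride, CC(C)(C)[Si](C)(C)Cl
Why: Standard silyl ether formation protects the secondary alcohol and provides the bulky pseudo-equatorial group that biases the ring conformation in step 3.

**Step 3**
Reactants: 3 (4R)-silyloxy enone; 4 (2E)-3-methylpent-2-en-4-yn-1-ol
Product: 6 (1R,4R)-4-[(tert-butyldimethylsilyl)oxy]-1-[(3E)-5-hydroxy-3-methylpent-3-en-1-yn-1-yl]-2,6,6-trimethylcyclohex-2-en-1-ol, via dilithiated enynol 5 (not isolated)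
Conditions: 4 (1.3 equiv), n-BuLi (2.6 equiv), THF, −78 → −20 °C; add 3, −78 °C → rt; H2O
Reagents that add atoms: none
Why: 1,2-Addition of the lithium acetylide to the non-enolisable ketone; with the silyloxy group pseudo-equatorial the C6 methyl on the opposite face is axial, so the acetylide should enter axially on the silyloxy face and give the alkynyl group cis to OTBS (1R), any minor diastereomer being removed by chromatography.

**Step 4**
Reactants: 6 alkynyl diol
Product: 7 (1R,4R)-4-[(tert-butyldimethylsilyl)oxy]-1-[(1E,3E)-5-hydroxy-3-methylpenta-1,3-dien-1-yl]-2,6,6-trimethylcyclohex-2-en-1-ol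
Conditions: NaAlH2(OCH2CH2OMe)2 (3.5 equiv), THF, 0 °C → rt; H2O, 1 M NaOH
Reagents that add atoms: none
Why: Hydroxyl-directed trans-hydroalumination of the tertiary propargylic alkoxide gives only the 7'E alkene after protonolysis, as in abscisic acid syntheses.

**Step 5**
Reactants: 7 dienediol
Product: 8 (2E,4E)-5-[(1R,4R)-4-[(tert-butyldimethylsilyl)oxy]-1-hydroxy-2,6,6-trimethylcyclohex-2-en-1-yl]-3-methylpenta-2,4-dienal
Conditions: MnO2 (15 equiv), CH2Cl2, rt
Reagents that add atoms: none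
Why: MnO2 oxidises only the primary dienylic alcohol, since the tertiary alcohol cannot be oxidised and the ring carbinol is silylated.

**Step 6**
Reactants: 8 silyloxy dienal
Product: 9 (2E,4E)-5-[(1R,4R)-1,4-dihydroxy-2,6,6-trimethylcyclohex-2-en-1-yl]-3-methylpenta-2,4-dienal
Conditions: Bu4NF (1.5 equiv), AcOH (1.5 equiv), THF, 0 °C → rt
Reagents that add atoms: none
Why: Buffered fluoride desilylation frees the ring carbinol without acid, which the tertiary allylic alcohol would not tolerate.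

**Step 7**
Reactants: 9 trans-diol dienal
Product: 10 (1S,4R)-4-hydroxy-3,5,5-trimethyl-4-[(1E,3E)-3-methyl-5-oxopenta-1,3-dien-1-yl]cyclohex-2-en-1-yl 4-nitrobenzoate
Conditions: PPh3, DIAD, 4-nitrobenzoic acid, THF, 0 °C → rt
Reagents that add atoms: 4-nitrobenzoic acid, OC(=O)c1ccc(cc1)[N+](=O)[O-]
Why: Mitsunobu esterification displaces the oxyphosphonium at the secondary allylic carbon by SN2 with inversion (the tertiary alcohol is inert and SN2' is blocked by the fully substituted alkene terminus), turning the trans-1,4-diol into the required cis arrangement.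

**Step 8**
Reactants: 10 nitrobenzoate
Product: 11 (2E,4E)-5-[(1R,4S)-1,4-dihydroxy-2,6,6-trimethylcyclohex-2-en-1-yl]-3-methylpenta-2,4-dienal
Conditions: K2CO3 (0.2 equiv), MeOH, 0 °C
Reagents that add atoms: none
Why: Transesterification of the activated aryl ester is fast at 0 °C with acyl–oxygen cleavage, so the new 3'S centre is retained and the dienal is untouched.

**Step 9**
Reactants: 12 fumaraldehyde bis(dimethyl acetal)
Product: 13 (2E)-4,4-dimethoxybut-2-enal
Conditions: Amberlyst-15 (cat.), H2O (1.5 equiv), acetone, rt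
Reagents that add atoms: water, O
Why: Acid-catalysed acetal hydrolysis stops after one end because the remaining acetal is then conjugated to an electron-poor enal and hydrolyses much more slowly.

**Step 10**
Reactants: 13 enal acetal; 14 triethyl 2-phosphonopropionate
Product: 16 ethyl (2E,4E)-6,6-dimethoxy-2-methylhexa-2,4-dienoate, via sodium phosphonate carbanion 15 (not isolated)
Conditions: NaH, THF, 0 °C; add 13, 0 °C → rt
Reagents that add atoms: none
Why: Horner–Wadsworth–Emmons olefination of an enal with an α-methyl phosphonoacetate is reliably E-selective for the trisubstituted alkene.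

**Step 11**
Reactants: 16 dienoate
Product: 17 (2E,4E)-6,6-dimethoxy-2-methylhexa-2,4-dien-1-ol
Conditions: iBu2AlH (2.2 equiv), CH2Cl2, −78 °C
Reagents that add atoms: none
Why: 1,2-Reduction of the conjugated ester to the allylic alcohol leaves the acetal and alkene geometry intact.

**Step 12**
Reactants: 17 dienol
Product: 18 (2E,4E)-6-bromo-1,1-dimethoxy-5-methylhexa-2,4-diene
Conditions: CBr4, PPh3, 2,6-lutidine (0.2 equiv), CH2Cl2, −20 → 0 °C
Reagents that add atoms: carbon tetrabromide, BrC(Br)(Br)Br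
Why: Appel bromination converts the primary allylic alcohol to the bromide under near-neutral conditions that spare the acetal.

**Step 13**
Reactants: 18 allylic bromide
Product: 19 tributyl[(2E,4E)-6,6-dimethoxy-2-methylhexa-2,4-dien-1-yl]phosphonium bromide
Conditions: PBu3, EtOAc, 0 °C → rt
Reagents that add atoms: tributylphosphine, CCCCP(CCCC)CCCC
Why: SN2 quaternisation of the primary allylic bromide gives the salt, and the trialkylphosphonium group is chosen because its ylide gives E-alkenes.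

**Step 14**
Reactants: 11 ε C15 aldehyde; 19 C7 phosphonium salt (1.5 equiv)
Product: 21 (1R,4S)-1-[(1E,3E,5E,7E,9E)-11,11-dimethoxy-3,7-dimethylundeca-1,3,5,7,9-pentaen-1-yl]-2,6,6-trimethylcyclohex-2-ene-1,4-diol, via phosphonium ylide 20 (not isolated)
Conditions: NaOMe (MeOH), CH2Cl2, rt, dark
Reagents that add atoms: none
Why: Wittig olefination of the dienal with the allylic tributylphosphonium ylide forms C11'=C12' mainly E and tolerates the free hydroxyls, which are only reversibly deprotonated.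

**Step 15**
Reactants: 21 pentaene acetal
Product: 22 (2E,4E,6E,8E,10E)-11-[(1R,4S)-1,4-dihydroxy-2,6,6-trimethylcyclohex-2-en-1-yl]-5,9-dimethylundeca-2,4,6,8,10-pentaenal
Conditions: PPTS (0.1 equiv), acetone–H2O (10:1), 0 °C, dark
Reagents that add atoms: water, O
Why: The polyene-conjugated dimethyl acetal ionises far more readily than the tertiary alcohol, so very mild acid hydrolysis frees the aldehyde selectively.

**Step 16 (key step)**
Reactants: 22 C22 pentaenal; 23 propanal
Product: 25 (2E,4E,6E,8E,10E,12E)-13-[(1R,4S)-1,4-dihydroxy-2,6,6-trimethylcyclohex-2-en-1-yl]-2,7,11-trimethyltrideca-2,4,6,8,10,12-hexaenal, via aldol adduct 24 (not isolated)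
Conditions: 23 (5 equiv, added over 4 h), KOH (0.5 equiv), MeOH–THF (3:1), 0 °C → rt, argon, dark
Reagents that add atoms: none
Why: Crossed aldol condensation in which 22 has no α-hydrogen and can only be the acceptor, the propanal enolate adds to its carbonyl and the aldol loses water by E1cB to the thermodynamically favoured 2E α-methyl enal, while slow addition limits propanal self-condensation and the base-only conditions spare the tertiary allylic alcohol.

**Step 17**
Reactants: 1 4-oxoisophorone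
Product: 26 (4S)-4-hydroxy-2,6,6-trimethylcyclohex-2-en-1-one
Conditions: RuCl[(S,S)-TsDPEN](p-cymene) (0.5 mol%), KOtBu (1 mol%), iPrOH, 25 °C; recrystallise
Reagents that add atoms: none
Why: The same asymmetric transfer hydrogenation with the mirror-image ligand gives the 4S carbinol that becomes C3 of the β ring.

**Step 18**
Reactants: 26 (4S)-hydroxy enone
Product: 27 (4S)-4-[(tert-butyldimethylsilyl)oxy]-2,6,6-trimethylcyclohex-2-en-1-one
Conditions: TBSCl, imidazole, DMF, rt
Reagents that add atoms: tert-butyldimethylsilyl chloride, CC(C)(C)[Si](C)(C)Cl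
Why: Silyl protection is needed for the enolate chemistry and also suppresses allylic C–O hydrogenolysis in the next step.

**Step 19**
Reactants: 27 (4S)-silyloxy enone
Product: 28 (4R)-4-[(tert-butyldimethylsilyl)oxy]-2,2,6-trimethylcyclohexan-1-one (C6 epimer mixture)
Conditions: H2 (1 atm), Pd/C (10%), EtOAc, rt
Reagents that add atoms: none
Why: Heterogeneous hydrogenation saturates the enone C=C only; the carbinol centre is untouched (its descriptor changes to R by priority alone) and the new C6 centre is irrelevant because it becomes sp2 in step 20.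

**Step 20**
Reactants: 28 saturated ketone
Product: 30 (4R)-4-[(tert-butyldimethylsilyl)oxy]-2,6,6-trimethylcyclohex-1-en-1-yl trifluoromethanesulfonate, via lithium enolate 29 (not isolated)
Conditions: LiN(iPr)2, THF, −78 °C; PhNTf2, −78 → 0 °C
Reagents that add atoms: N-phenylbis(trifluoromethanesulfonimide), O=S(=O)(N(c1ccccc1)S(=O)(=O)C(F)(F)F)C(F)(F)F
Why: The only α-hydrogen is at C6, so both epimers give one enolate, which is trapped on oxygen as the enol triflate.

**Step 21**
Reactants: 30 enol triflate; 4 (2E)-3-methylpent-2-en-4-yn-1-ol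
Product: 31 (2E)-5-[(4R)-4-[(tert-butyldimethylsilyl)oxy]-2,6,6-trimethylcyclohex-1-en-1-yl]-3-methylpent-2-en-4-yn-1-ol
Conditions: Pd(PPh3)4 (5 mol%), CuI (10 mol%), iPr2NH, DMF, rt
Reagents that add atoms: none
Why: Sonogashira coupling joins the hindered enol triflate to the terminal alkyne and carries the 9E geometry in from the enynol unchanged.

**Step 22**
Reactants: 31 C15 enynol
Product: 32 tert-butyl{[(1R)-4-[(3E)-5-bromo-3-methylpent-3-en-1-yn-1-yl]-3,5,5-trimethylcyclohex-3-en-1-yl]oxy}dimethylsilane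
Conditions: CBr4, PPh3, 2,6-lutidine (0.2 equiv), CH2Cl2, −20 °C
Reagents that add atoms: carbon tetrabromide, BrC(Br)(Br)Br
Why: Appel bromination under neutral conditions avoids the allylic cation that would scramble the 9E double bond.

**Step 23**
Reactants: 32 allylic bromide
Product: 33 tributyl[(2E)-5-[(4R)-4-[(tert-butyldimethylsilyl)oxy]-2,6,6-trimethylcyclohex-1-en-1-yl]-3-methylpent-2-en-4-yn-1-yl]phosphonium bromide
Conditions: PBu3, EtOAc, 0 °C → rt
Reagents that add atoms: tributylphosphine, CCCCP(CCCC)CCCC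
Why: SN2 quaternisation gives the acetylenic C15 salt without acid, and the tributylphosphonium ylide favours the E-alkene.

**Step 24**
Reactants: 25 C25 hexaenal; 33 acetylenic C15 phosphonium salt (1.5 equiv)
Product: 35 (3R,3'S,6'R)-3-[(tert-butyldimethylsilyl)oxy]-7,8-didehydro-β,ε-carotene-3',6'-diol, via phosphonium ylide 34 (not isolated)
Conditions: NaOMe (MeOH), CH2Cl2, rt, argon, dark; chromatography
Reagents that add atoms: none
Why: Wittig olefination forms C11=C12 mainly E and completes the C40 skeleton without touching the three stereocentres; the minor 11Z isomer is removed by chromatography.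

**Step 25**
Reactants: 35 silyl ether
Product: 36 (3R,3'S,6'R)-7,8-didehydro-β,ε-carotene-3,3',6'-triol (target)
Conditions: Bu4NF, THF, 0 °C → rt, argon, dark
Reagents that add atoms: none
Why: Fluoride desilylation is non-acidic, so the polyene, the 9E enyne and the tertiary allylic alcohol survive.

## Compound list

1 | 4-oxoisophorone (2,6,6-trimethylcyclohex-2-ene-1,4-dione) | CC1=CC(=O)CC(C)(C)C1=O | starting material
2 | (4R)-4-hydroxy-2,6,6-trimethylcyclohex-2-en-1-one | CC1=C[C@H](O)CC(C)(C)C1=O | intermediate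
3 | (4R)-4-[(tert-butyldimethylsilyl)oxy]-2,6,6-trimethylcyclohex-2-en-1-one | CC1=C[C@H](O[Si](C)(C)C(C)(C)C)CC(C)(C)C1=O | intermediate
4 | (2E)-3-methylpent-2-en-4-yn-1-ol | C#C/C(C)=C/CO | starting material
5 | dilithiated enynol (lithium (2E)-5-lithio-3-methylpent-2-en-4-yn-1-olate) | [Li]C#C/C(C)=C/CO[Li] | intermediate
6 | (1R,4R)-4-[(tert-butyldimethylsilyl)oxy]-1-[(3E)-5-hydroxy-3-methylpent-3-en-1-yn-1-yl]-2,6,6-trimethylcyclohex-2-en-1-ol | CC1=C[C@H](O[Si](C)(C)C(C)(C)C)CC(C)(C)[C@]1(O)C#C/C(C)=C/CO | intermediate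
7 | (1R,4R)-4-[(tert-butyldimethylsilyl)oxy]-1-[(1E,3E)-5-hydroxy-3-methylpenta-1,3-dien-1-yl]-2,6,6-trimethylcyclohex-2-en-1-ol | CC1=C[C@H](O[Si](C)(C)C(C)(C)C)CC(C)(C)[C@]1(O)/C=C/C(C)=C/CO | intermediate
8 | (2E,4E)-5-[(1R,4R)-4-[(tert-butyldimethylsilyl)oxy]-1-hydroxy-2,6,6-trimethylcyclohex-2-en-1-yl]-3-methylpenta-2,4-dienal | CC1=C[C@H](O[Si](C)(C)C(C)(C)C)CC(C)(C)[C@]1(O)/C=C/C(C)=C/C=O | intermediate
9 | (2E,4E)-5-[(1R,4R)-1,4-dihydroxy-2,6,6-trimethylcyclohex-2-en-1-yl]-3-methylpenta-2,4-dienal | CC1=C[C@H](O)CC(C)(C)[C@]1(O)/C=C/C(C)=C/C=O | intermediate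
10 | (1S,4R)-4-hydroxy-3,5,5-trimethyl-4-[(1E,3E)-3-methyl-5-oxopenta-1,3-dien-1-yl]cyclohex-2-en-1-yl 4-nitrobenzoate | CC1=C[C@@H](OC(=O)c2ccc(cc2)[N+](=O)[O-])CC(C)(C)[C@]1(O)/C=C/C(C)=C/C=O | intermediate
11 | (2E,4E)-5-[(1R,4S)-1,4-dihydroxy-2,6,6-trimethylcyclohex-2-en-1-yl]-3-methylpenta-2,4-dienal | CC1=C[C@@H](O)CC(C)(C)[C@]1(O)/C=C/C(C)=C/C=O | intermediate
12 | fumaraldehyde bis(dimethyl acetal) ((2E)-1,1,4,4-tetramethoxybut-2-ene) | COC(OC)/C=C/C(OC)OC | starting material
13 | (2E)-4,4-dimethoxybut-2-enal | COC(OC)/C=C/C=O | intermediate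
14 | triethyl 2-phosphonopropionate (ethyl 2-(diethoxyphosphoryl)propanoate) | CCOC(=O)C(C)P(=O)(OCC)OCC | starting material
15 | sodium phosphonate carbanion of 14 | CCOC(=O)[C-](C)P(=O)(OCC)OCC.[Na+] | intermediate
16 | ethyl (2E,4E)-6,6-dimethoxy-2-methylhexa-2,4-dienoate | CCOC(=O)/C(C)=C/C=C/C(OC)OC | intermediate
17 | (2E,4E)-6,6-dimethoxy-2-methylhexa-2,4-dien-1-ol | OC/C(C)=C/C=C/C(OC)OC | intermediate
18 | (2E,4E)-6-bromo-1,1-dimethoxy-5-methylhexa-2,4-diene | BrC/C(C)=C/C=C/C(OC)OC | intermediate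
19 | tributyl[(2E,4E)-6,6-dimethoxy-2-methylhexa-2,4-dien-1-yl]phosphonium bromide | CCCC[P+](CCCC)(CCCC)C/C(C)=C/C=C/C(OC)OC.[Br-] | intermediate
20 | phosphonium ylide of 19 | CCCC[P+](CCCC)(CCCC)[CH-]/C(C)=C/C=C/C(OC)OC | intermediate
21 | (1R,4S)-1-[(1E,3E,5E,7E,9E)-11,11-dimethoxy-3,7-dimethylundeca-1,3,5,7,9-pentaen-1-yl]-2,6,6-trimethylcyclohex-2-ene-1,4-diol | CC1=C[C@@H](O)CC(C)(C)[C@]1(O)/C=C/C(C)=C/C=C/C(C)=C/C=C/C(OC)OC | intermediate
22 | (2E,4E,6E,8E,10E)-11-[(1R,4S)-1,4-dihydroxy-2,6,6-trimethylcyclohex-2-en-1-yl]-5,9-dimethylundeca-2,4,6,8,10-pentaenal | CC1=C[C@@H](O)CC(C)(C)[C@]1(O)/C=C/C(C)=C/C=C/C(C)=C/C=C/C=O | intermediate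
23 | propanal | CCC=O | starting material
24 | aldol adduct, (4E,6E,8E,10E,12E)-13-[(1R,4S)-1,4-dihydroxy-2,6,6-trimethylcyclohex-2-en-1-yl]-3-hydroxy-2,7,11-trimethyltrideca-4,6,8,10,12-pentaenal (C2/C3 diastereomer mixture) | CC1=C[C@@H](O)CC(C)(C)[C@]1(O)/C=C/C(C)=C/C=C/C(C)=C/C=C/C(O)C(C)C=O | intermediate
25 | (2E,4E,6E,8E,10E,12E)-13-[(1R,4S)-1,4-dihydroxy-2,6,6-trimethylcyclohex-2-en-1-yl]-2,7,11-trimethyltrideca-2,4,6,8,10,12-hexaenal | CC1=C[C@@H](O)CC(C)(C)[C@]1(O)/C=C/C(C)=C/C=C/C(C)=C/C=C/C=C(C)/C=O | intermediate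
26 | (4S)-4-hydroxy-2,6,6-trimethylcyclohex-2-en-1-one | CC1=C[C@@H](O)CC(C)(C)C1=O | intermediate
27 | (4S)-4-[(tert-butyldimethylsilyl)oxy]-2,6,6-trimethylcyclohex-2-en-1-one | CC1=C[C@@H](O[Si](C)(C)C(C)(C)C)CC(C)(C)C1=O | intermediate
28 | (4R)-4-[(tert-butyldimethylsilyl)oxy]-2,2,6-trimethylcyclohexan-1-one (C6 epimer mixture) | CC1C[C@@H](O[Si](C)(C)C(C)(C)C)CC(C)(C)C1=O | intermediate
29 | lithium (4R)-4-[(tert-butyldimethylsilyl)oxy]-2,6,6-trimethylcyclohex-1-en-1-olate | [Li]OC1=C(C)C[C@@H](O[Si](C)(C)C(C)(C)C)CC1(C)C | intermediate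
30 | (4R)-4-[(tert-butyldimethylsilyl)oxy]-2,6,6-trimethylcyclohex-1-en-1-yl trifluoromethanesulfonate | FC(F)(F)S(=O)(=O)OC1=C(C)C[C@@H](O[Si](C)(C)C(C)(C)C)CC1(C)C | intermediate
31 | (2E)-5-[(4R)-4-[(tert-butyldimethylsilyl)oxy]-2,6,6-trimethylcyclohex-1-en-1-yl]-3-methylpent-2-en-4-yn-1-ol | OC/C=C(\C)C#CC1=C(C)C[C@@H](O[Si](C)(C)C(C)(C)C)CC1(C)C | intermediate
32 | tert-butyl{[(1R)-4-[(3E)-5-bromo-3-methylpent-3-en-1-yn-1-yl]-3,5,5-trimethylcyclohex-3-en-1-yl]oxy}dimethylsilane | BrC/C=C(\C)C#CC1=C(C)C[C@@H](O[Si](C)(C)C(C)(C)C)CC1(C)C | intermediate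
33 | tributyl[(2E)-5-[(4R)-4-[(tert-butyldimethylsilyl)oxy]-2,6,6-trimethylcyclohex-1-en-1-yl]-3-methylpent-2-en-4-yn-1-yl]phosphonium bromide | CCCC[P+](CCCC)(CCCC)C/C=C(\C)C#CC1=C(C)C[C@@H](O[Si](C)(C)C(C)(C)C)CC1(C)C.[Br-] | intermediate
34 | phosphonium ylide of 33 | CCCC[P+](CCCC)(CCCC)[CH-]/C=C(\C)C#CC1=C(C)C[C@@H](O[Si](C)(C)C(C)(C)C)CC1(C)C | intermediate
35 | (3R,3'S,6'R)-3-[(tert-butyldimethylsilyl)oxy]-7,8-didehydro-β,ε-carotene-3',6'-diol | CC1=C[C@@H](O)CC(C)(C)[C@]1(O)/C=C/C(C)=C/C=C/C(C)=C/C=C/C=C(C)/C=C/C=C(\C)C#CC1=C(C)C[C@@H](O[Si](C)(C)C(C)(C)C)CC1(C)C | intermediate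
36 | (3R,3'S,6'R)-7,8-didehydro-β,ε-carotene-3,3',6'-triol (CNP0113828.1) | CC1=C[C@@H](O)CC(C)(C)[C@]1(O)/C=C/C(C)=C/C=C/C(C)=C/C=C/C=C(C)/C=C/C=C(\C)C#CC1=C(C)C[C@@H](O)CC1(C)C | target

## Step count and risk

Total step count: 25.
Longest linear sequence: 13 steps (1–8, 14–16, 24, 25).

Three steps most likely to fail:

**Step 3 (facial selectivity of the acetylide addition).** If the acetylide enters mainly trans to the silyloxy group, the inversion strategy is dropped and the cis-diol is built directly. The fallback sets out from the enantiomeric ketone 27. The dianion 5 is added to 27 to give (1R,4S)-4-[(tert-butyldimethylsilyl)oxy]-1-[(3E)-5-hydroxy-3-methylpent-3-en-1-yn-1-yl]-2,6,6-trimethylcyclohex-2-en-1-ol F1. Reduction with NaAlH2(OCH2CH2OMe)2 gives (1R,4S)-4-[(tert-butyldimethylsilyl)oxy]-1-[(1E,3E)-5-hydroxy-3-methylpenta-1,3-dien-1-yl]-2,6,6-trimethylcyclohex-2-en-1-ol F2. MnO2 then gives (2E,4E)-5-[(1R,4S)-4-[(tert-butyldimethylsilyl)oxy]-1-hydroxy-2,6,6-trimethylcyclohex-2-en-1-yl]-3-methylpenta-2,4-dienal F3, and Bu4NF/AcOH desilylation delivers 11, where the route is rejoined before step 14.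

**Step 7 (Mitsunobu inversion next to a free tertiary alcohol and an enal).** Elimination or 3',6'-ether formation may dominate.

**Step 16 (crossed aldol against propanal self-condensation and over-homologation).** If the cross-condensation cannot be made clean, the same C13=C14 bond is formed by olefination. The fallback sets out from 22, which is treated with 2-(triphenylphosphoranylidene)propanal (CH2Cl2, 40 °C, dark) to give 25 directly, where the route is rejoined before step 24. No new compound is made.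

## Further compounds

F1 | step 3 | (1R,4S)-4-[(tert-butyldimethylsilyl)oxy]-1-[(3E)-5-hydroxy-3-methylpent-3-en-1-yn-1-yl]-2,6,6-trimethylcyclohex-2-en-1-ol | CC1=C[C@@H](O[Si](C)(C)C(C)(C)C)CC(C)(C)[C@]1(O)C#C/C(C)=C/CO
F2 | step 3 | (1R,4S)-4-[(tert-butyldimethylsilyl)oxy]-1-[(1E,3E)-5-hydroxy-3-methylpenta-1,3-dien-1-yl]-2,6,6-trimethylcyclohex-2-en-1-ol | CC1=C[C@@H](O[Si](C)(C)C(C)(C)C)CC(C)(C)[C@]1(O)/C=C/C(C)=C/CO
F3 | step 3 | (2E,4E)-5-[(1R,4S)-4-[(tert-butyldimethylsilyl)oxy]-1-hydroxy-2,6,6-trimethylcyclohex-2-en-1-yl]-3-methylpenta-2,4-dienal | CC1=C[C@@H](O[Si](C)(C)C(C)(C)C)CC(C)(C)[C@]1(O)/C=C/C(C)=C/C=O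
F0 | step 16 | none | none
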